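Readings and results were computed from invented constants, and the scatter is random.

**Per molar.** Watch the unit here: per molar, not per minute. Suppose you treat the two substrates as one pool, fair while the two hands stay near equal. Suppose too that it takes one reagent per substrate, at a rate proportional to catalyst, reagent and substrate. Integrate that rate in closed form, and whatever the catalyst does in time stays inside one integral. That integral of rate constant times catalyst equals the logarithm of reagent's remaining share over substrate's remaining share, divided by the difference of their charges. With equal charges it becomes converted share over remaining share, divided by the charge.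

| setting | zeta | epsilon | alpha | flask |
|---|---|---|---|---|
| left-handed substrate | 0.25 M | 0.25 M | 0.38 M | 0.25 M |
| right-handed substrate | 0.25 M | 0.25 M | 0.38 M | 0.25 M |
| reagent | 1 equiv | 4 equiv | 2 equiv | 2.00 equiv |
| free catalyst | 0.2 mol% | 0.2 mol% | 0.2 mol% | 0.2 mol% |
| added ligand | 1.7 mM | 1.7 mM | 1.7 mM | 1.7 mM |
| remark | run made earlier | run made earlier | run made earlier |  |
| time |  |  |  | 20 min |

| run | time / min | left-handed product / % | right-handed product / % | left-handed substrate / % |
|---|---|---|---|---|
| zeta | 3.00 | 6.4 | 0.7 | 43.6 |
| zeta | 6.00 | 11.4 | 3.5 | 42.2 |
| zeta | 10.0 | 14.1 | 4.5 | 38.6 |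
| zeta | 12.0 | 14.5 | 5.0 | 39.1 |
| zeta | 15.0 | 17.7 | 6.2 | 38.5 |
| zeta | 20.0 | 18.9 | 4.9 | 39.8 |
| epsilon | 1.33 | 13.2 | 1.8 | 39.6 |
| epsilon | 4.00 | 27.4 | 5.1 | 28.7 |
| epsilon | 8.00 | 40.6 | 11.3 | 21.7 |
| epsilon | 10.0 | 41.3 | 12.8 | 21.7 |
| epsilon | 15.0 | 45.0 | 15.3 | 16.5 |
| epsilon | 20.0 | 49.5 | 18.6 | 15.7 |
| alpha | 4.00 | 30.3 | 7.4 | 30.3 |
| alpha | 8.00 | 36.7 | 11.0 | 24.0 |
| alpha | 12.0 | 42.8 | 14.3 | 21.1 |
| alpha | 15.0 | 43.8 | 14.0 | 20.0 |
| alpha | 20.0 | 44.6 | 18.7 | 16.6 |

(standard deviation of a reading: 1 percentage point)

- free catalyst is single-handed; left-handed substrate and right-handed substrate are mirror images of each other, charged as a racemate, each of them at the stated concentration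
- what was read earlier has a scatter of 1 percentage point, one standard deviation
- an excess is the difference of the two amounts in percent of their sum
- an excess is below zero if the other one leads

* left-handed product and right-handed product together, in percent of the left-handed substrate and right-handed substrate charged together, at 20 min
* excess of left-handed product over right-handed product in the product at 20 min
* whether the exchange between left-handed substrate and right-handed substrate keeps pace with the reaction: how far the product's excess at 20 min gets from its value without exchange to its value with instant exchange (above 80% keeps pace, below 20% hardly takes part, else lags behind)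

**Two ways.** I take the readings at 20 min. In zeta the reagent is the limiting reagent, at half of the substrates together, and the formula gives 1.50 M⁻¹. In epsilon the reagent is in excess, and it gives 1.45 M⁻¹. That is the first way. The second is alpha, with equal charges and the same loading on more substrate, so its catalyst is higher by the ratio of the substrate charges. Scaled back by that ratio, it gives 1.49 M⁻¹. These are readings with their scatter, yet they agree, so I trust them. Their mean, 1.48 M⁻¹, is what I carry: the catalyst dose, the time integral of rate constant times catalyst up to 20 min for 0.2 mol% catalyst on 0.25 M. The flask has equal charges of reagent and of the two substrates together, so my own total is 42.5%.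

**The forecast.** It expects 42% product, an excess of 50%, and an exchange that keeps pace, noting: “The substrate stays nearly racemic”. My total is higher.

**The flask.** It gives 43.9% product, an excess of 44.3%, and an exchange that keeps pace, 85% of the way. The forecast's excess stands 5.7 percentage points higher.

    reagent + free catalyst + left-handed substrate → free catalyst + left-handed product (k = 490 M⁻² min⁻¹)
    reagent + free catalyst + right-handed substrate → free catalyst + right-handed product (k = 72.0 M⁻² min⁻¹)
    left-handed substrate ⇌ right-handed substrate (k = 0.240 min⁻¹)
    reagent + free catalyst → spent catalyst (k = 0.0150 M⁻¹ min⁻¹)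
    free catalyst + added ligand ⇌ idle complex (K = 1700 M⁻¹, k = 43.0 M⁻¹ min⁻¹)
    left-handed product ⇌ right-handed product (k = 0.0190 min⁻¹)

**Two clocks.** In the flask, the half-life of left-handed substrate by its forward exchange alone, 2.9 min, is shorter than the 11 min half-life of reagent by the making of left-handed product alone, with the other concentrations held at their charge. At 20.0 min the flask holds 27.3% left-handed and 28.7% right-handed substrate. Read back from the flask's total, the dose is 1.57 M⁻¹. Scaled by catalyst to the neighbour flask with 0.5 mol%, it gives 66.2% product, and that neighbour flask gives 66.8%.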